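1.08 min of clock are missing from Tuesday's run. This is the lag τ (the induction period): the time at which the straight line through its first two readings, of slope V, meets the charge.

| flask | starting material | free catalyst | time |
|---|---|---|---|
| Tuesday's | 0.200 M | 0.00600 M |  |
| Thursday's | 0.300 M | 0.00600 M |  |
| Wednesday's | 0.200 M | 0.0120 M |  |
| Monday's | 0.410 M | 0.00600 M | 30 min |

| Tuesday's run: time / min | Tuesday's run: [starting material] / M | Thursday's run: time / min | Thursday's run: [starting material] / M | Wednesday's run: time / min | Wednesday's run: [starting material] / M |
|---|---|---|---|---|---|
| 2.3 | 0.1924 | 2.3 | 0.2917 | 2.3 | 0.1848 |
| 6.9 | 0.1638 | 6.9 | 0.2598 | 6.9 | 0.1298 |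
| 13 | 0.1275 | 13 | 0.2204 | 13 | 0.0705 |
| 21 | 0.0854 | 21 | 0.1687 | 21 | 0.0251 |
| 30 | 0.0497 | 30 | 0.1170 | 30 | 0.0085 |

(scatter of a reading: 6 × 10⁻⁴ M)

* the exponent of [free catalyst] in the starting rate at the charge of the Tuesday's run (at the point where two percent of the starting material have become product)
* the exponent of [starting material] in the starting rate at the charge of the Tuesday's run (at the point where two percent of the starting material have become product) (one fixed amount of product, the same in the runs compared)
* starting material in the Monday's run at 30 min, as a share of the starting material charged

- Overall: starting material -> product, with free catalyst as catalyst.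
- Constant volume, constant temperature.
- Bound and free are read together.
- An order is taken over about fifteen percent of the charge, up and down.

Wednesday's run reads 1.03 min and Thursday's 1.10 min, so the readings show one lag at each charge.

One chemist, who made the forecast, looks at the doubling. V reads 0.00622 M min⁻¹ in Tuesday's run and 0.0120 M min⁻¹ in Wednesday's, twice as much, an order of 0.948. Her forecast halves Wednesday's rates, finds that they match Tuesday's at equal starting material, says “the order in catalyst is about 1”, and gives 0.95 in free catalyst, 0.3 in starting material and 52% for Monday's run.

The other chemist objects that the question is asked at a mark, 0.00400 M of product, and not at V. At V, Tuesday's run would make that in 0.643 min, less than τ. Her ratio for Tuesday's run is 0.597; this mark ratio m, the product at the mark divided by V times τ, is 0.310 for Wednesday's run. Far above one, the mark lies past the lag and keeps the order of V. Far below one, with τ held fixed, the rate is still climbing from zero, product grows as the square of time, and the rate at a fixed product goes as the root of V, so the order is 0.5 times that of V. Both ratios lie below one, so she commits to an order in free catalyst between 0.5 and one.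

The simulation gives 0.68 and 0.13 for the orders in free catalyst and starting material, and 51.4% for Monday's run.

    active catalyst + starting material ⇌ catalyst-substrate complex, settled at all times (24.30 M⁻¹)
    catalyst-substrate complex → product + active catalyst (1.344 min⁻¹)
    free catalyst → active catalyst (0.7920 min⁻¹)
    2 active catalyst → 2 spent catalyst (10.20 M⁻¹ min⁻¹)

The order in free catalyst stands below one because of the slow conversion of free catalyst into active catalyst: the same flasks with that conversion instant give 1.0 against 0.68. Instant conversion is the region of a mark ratio far above one, where the forecast's view holds, as it does for V read between 2.3 min and 6.9 min. The mark ratio also sorts the runs. Wednesday's run, at 0.310, stands at 60.0% of its V at the mark, Tuesday's, at 0.597, at 73.4%, and Thursday's, with V of 0.00693 M min⁻¹ and between them at 0.535, at 68.7%.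

(The readings were generated by integration for an exercise, noise included.)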